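**Retrosynthetic overview**

1. The target 30 comes from periodate cleavage of the C6–C7 bond of a 6-hydroxy-7,20-hemiketal. Ring B (C5–C6–C7–C8–C9–C10) is a temporary carbocycle whose opening gives the C6 aldehyde and the 7,20-lactone in one step.
2. Ring D comes from a 5-exo vinyl-radical closure (C16–C13). The quaternary C8 and C9–H come from dissolving-metal reductive alkylation of a Δ8(9)-7-ketone. The C15 carbinol comes from allylic oxidation and exo-face hydride reduction.
3. Key disconnection: C3–C4 and C5–C10 are formed by an intramolecular Diels–Alder reaction of a 3-(cyclohexadienyl)-4-methoxy-2-pyranone, C20(=O)–C10=C1(OMe)–C2=C3–O, with a tethered Me2C4=C5H alkene. Rings A and B close together; the C20(=O)–O–C3 lactone bridge is a second temporary ring that stores C20 and the cis C3 oxygen.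
4. Enabling feature: in ring A, C10 carries C20 and sits next to the oxygenated C1, with the oxygenated C3 para to it. This is the substitution pattern of a 4-alkoxy-2-pyranone. C5 and C10 are joined through C6–C7–C8–C9, and C6 (aldehyde) and C7 (lactone carbonyl) are the two ends of a cleaved ring B bond.
5. Ring order: C (Diels–Alder with butadiene), then A + B (key step), then D (radical), then B opened (last step). One carbinol centre (C7, from catalytic asymmetric allylboration) sets the absolute configuration and is erased after the key step.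

Key step: step 9

Remarks: atom numbers C1–C20 are the ent-kaurane numbers of the target (C6 = aldehyde carbon, C7 = lactone carbonyl, C20 = lactone OCH2). 4-Methoxy-2H-pyran-2-one (9) is taken as a purchasable building block.

**Route**

Step 1
Reactants: 1 methyl propiolate
Product: 2 methyl 3-bromopropiolate
Conditions: NBS, AgNO3 (cat.), acetone, rt
Reagents that add atoms: N-bromosuccinimide, O=C1CCC(=O)N1Br
Why: Silver-catalysed electrophilic bromination of the terminal alkyne C–H gives the bromoalkyne (no stereocentre).

Step 2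
Reactants: 2 methyl 3-bromopropiolate; 3 buta-1,3-diene
Product: 4 methyl 2-bromocyclohexa-1,4-diene-1-carboxylate
Conditions: toluene, hydroquinone (cat.), sealed tube, 90 °C
Reagents that add atoms: none
Why: Diels–Alder reaction of butadiene with the activated bromopropiolate builds ring C as a cyclohexa-1,4-diene carrying the vinyl bromide (future C9) and the ester carbon (future C7) on adjacent carbons; no stereocentre.

Step 3
Reactants: 4 methyl 2-bromocyclohexa-1,4-diene-1-carboxylate
Product: 5 (2-bromocyclohexa-1,4-dien-1-yl)methanol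
Conditions: i-Bu2AlH (2.2 equiv), CH2Cl2, −78 → 0 °C; aq. potassium sodium tartrate
Reagents that add atoms: none
Why: Hydride 1,2-reduction of the conjugated ester to the allylic alcohol; the vinyl bromide and the skipped diene are untouched.

Step 4
Reactants: 5 (2-bromocyclohexa-1,4-dien-1-yl)methanol
Product: 6 2-bromocyclohexa-1,4-diene-1-carbaldehyde
Conditions: Dess–Martin periodinane, CH2Cl2, 0 °C → rt
Reagents that add atoms: none
Why: Dess–Martin oxidation of the primary allylic alcohol to the enal under non-basic conditions that spare the oxidation-prone cyclohexa-1,4-diene.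

Step 5
Reactants: 6 2-bromocyclohexa-1,4-diene-1-carbaldehyde
Product: 7 (1R)-1-(2-bromocyclohexa-1,4-dien-1-yl)but-3-en-1-ol
Conditions: allylboronic acid pinacol ester, (R)-TRIP [(R)-3,3'-bis(2,4,6-triisopropylphenyl)-1,1'-binaphthyl-2,2'-diyl hydrogen phosphate] (5 mol %), toluene, −30 °C
Reagents that add atoms: allylboronic acid pinacol ester, C=CCB1OC(C)(C)C(C)(C)O1
Why: Chiral phosphoric acid-catalysed allylboration through a closed chair transition state; the acid enantiomer is chosen for Re-face addition and sets the single controlling stereocentre C7 as (R).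

Step 6
Reactants: 7 (1R)-1-(2-bromocyclohexa-1,4-dien-1-yl)but-3-en-1-ol
Product: 8 (1R)-1-(2-bromocyclohexa-1,4-dien-1-yl)-4-methylpent-3-en-1-ol
Conditions: 2-methyl-2-butene (excess), second-generation Grubbs catalyst RuCl2(=CHPh)(PCy3)(H2IMes) (5 mol %), CH2Cl2, 40 °C
Reagents that add atoms: 2-methyl-2-butene, CC=C(C)C
Why: Olefin cross-metathesis of the terminal alkene installs the Me2C4=C5H dienophile; the tetrasubstituted vinyl bromide and the unstrained ring alkene are inert and C7 is untouched.

Step 7
Reactants: 9 4-methoxy-2H-pyran-2-one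
Product: 10 3-bromo-4-methoxy-2H-pyran-2-one
Conditions: NBS, MeCN, rt
Reagents that add atoms: N-bromosuccinimide, O=C1CCC(=O)N1Br
Why: Electrophilic bromination of the vinylogous carbonate at its nucleophilic C3 position, between the carbonyl and the enol ether carbon.

Step 8
Reactants: 8 (1R)-1-(2-bromocyclohexa-1,4-dien-1-yl)-4-methylpent-3-en-1-ol; 10 3-bromo-4-methoxy-2H-pyran-2-one
Product: 12 3-{2-[(1R)-1-hydroxy-4-methylpent-3-en-1-yl]cyclohexa-1,4-dien-1-yl}-4-methoxy-2H-pyran-2-one, via pinacol boronate 11 (not isolated)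
Conditions: B2pin2, PdCl2(dppf), KOAc, 1,4-dioxane, 85 °C; then 10, Pd(OAc)2, SPhos, aq. K3PO4, 45 °C
Reagents that add atoms: bis(pinacolato)diboron, CC1(C)OB(OC1(C)C)B1OC(C)(C)C(C)(C)O1 (its boron is carried by 11 only)
Why: One-pot Miyaura borylation of the vinyl bromide and Suzuki–Miyaura coupling with bromopyranone 10 form the C9–C10 bond under weakly basic conditions that leave the pyranone and the free carbinol intact; no stereocentre changes.

Step 9
Reactants: 12 3-{2-[(1R)-1-hydroxy-4-methylpent-3-en-1-yl]cyclohexa-1,4-dien-1-yl}-4-methoxy-2H-pyran-2-one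
Product: 13 lactone-bridged cycloadduct (ring A = 2-oxabicyclo[2.2.2]oct-5-en-3-one with C1(OMe)=C2 and the C20(=O)–O–C3 bridge; ring B with (7R)-OH and C8=C9; ring C cyclohexa-1,4-diene; H-5 trans to C20; 7-OH cis to C20)
Conditions: toluene (0.005 M, degassed), BHT (cat.), 110 °C
Reagents that add atoms: none
Why: Thermal, concerted but asynchronous [4+2] cycloaddition in which the pyranone diene C10=C1–C2=C3 adds across the tethered, electron-rich Me2C4=C5H alkene, forming C5–C10 and C3–C4; the closest known reaction type is the intramolecular Diels–Alder reaction of 2-pyranones with unactivated trisubstituted alkenes, which gives 2-oxabicyclo[2.2.2]octenones without loss of CO2 at about 100 °C. Ring A closes as the cyclohexene of the cycloadduct (both new bonds), ring B closes as the six-membered tether ring C10–C9=C8–C7–C6–C5 in the fused mode (the cis C8=C9 bond of ring C holds diene and dienophile together), and the pyranone becomes the bridging lactone. C3 is tied to C10 because both lie on the same face of the flat pyranone, so the C3 oxygen is cis to C20; C5 follows from the exo arrangement, in which the tether lies under the lactone carbonyl and H-5 ends trans to C20; the absolute sense at C10, C3 and C5 is set by the C7 carbinol. The step needs regioselectivity (C5 to C10 and C4 to C3, against the polarity preference), exo over endo selectivity and face selectivity. The short tether allows only the fused regiochemistry, and in toluene the C7 hydroxyl, pseudo-axial on the forming boat-like ring B to avoid allylic strain with C14H2, hydrogen-bonds to the pyranone carbonyl (C20=O); this lowers the diene LUMO and holds C20=O over the tether (exo) on the face opposite to the incoming alkene, so that (7R) translates into the required C10 configuration. The endo mode would have to trade this hydrogen bond for a weaker contact to the enol ether oxygen.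

Step 10
Reactants: 13 lactone-bridged cycloadduct
Product: 14 Δ8(9)-7-ketone (enone in ring B, otherwise as 13)
Conditions: Dess–Martin periodinane, pyridine, CH2Cl2, 0 °C
Reagents that add atoms: none
Why: Dess–Martin oxidation of the allylic C7 carbinol gives the enone needed for the next step and erases the controlling stereocentre, which is no longer needed.

Step 11
Reactants: 14 Δ8(9)-7-ketone
Product: 16 C8-(2-bromoallyl) 7-ketone (H-9 trans to C20; bromoallyl group cis to H-9), via lithium enolate 15 (not isolated)
Conditions: Li (2.1 equiv), t-BuOH (1.0 equiv), NH3(l)/THF, −78 °C; then 2,3-dibromopropene, −78 → −40 °C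
Reagents that add atoms: 2,3-dibromopropene, C=C(Br)CBr
Why: Dissolving-metal reduction of the enone with axial protonation at C9 (H-9 trans to the axial C20 carbon) gives the C8 lithium enolate regiospecifically, which is C-allylated by the allylic bromide on the face anti to C20 and cis to H-9 (reductive alkylation), setting C9 and the quaternary C8.

Step 12
Reactants: 16 C8-(2-bromoallyl) 7-ketone
Product: 17 lactone-bridged ent-kaur-16-en-7-one (rings A–D; C1 methyl enol ether; C20(=O)–O–C3 lactone)
Conditions: Bu3SnH (1.5 equiv, 0.1 M), azobisisobutyronitrile (cat.), benzene, 80 °C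
Reagents that add atoms: none
Why: Tin hydride-mediated vinyl radical cyclization, 5-exo-trig onto C13 of the ring C alkene, closes ring D; only the cis-bridged bicyclo[3.2.1]octane can form, so C13 is fixed by C8, and the high tin hydride concentration traps the kinetic C12 radical before homoallyl rearrangement.

Step 13
Reactants: 17 lactone-bridged ent-kaur-16-en-7-one
Product: 19 7,20-epoxy hemiketal diol (3-OH cis to C20; 7-OH; C1 methyl enol ether; Δ16), via lithium enolate 18 (not isolated)
Conditions: LiN(i-Pr)2 (1.2 equiv), THF, −78 °C; then LiAlH4, −78 → 0 °C; aq. potassium sodium tartrate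
Reagents that add atoms: none
Why: The C7 ketone is protected in situ as its lithium enolate so that LiAlH4 reduces only the bridging lactone to the C20 primary alcohol and the C3 carbinol (C3–O bond and configuration untouched); on work-up the regenerated ketone is captured by the C20 hydroxyl as the 7,20-hemiketal, whose C7 configuration is dictated by the bridge.

Step 14
Reactants: 19 7,20-epoxy hemiketal diol
Product: 21 6-hydroxy-7,20-epoxy hemiketal (6-OH trans to C20), via tripotassium salt 20 (not isolated)
Conditions: KN(SiMe3)2 (3.5 equiv), THF, −78 °C; then 2-(phenylsulfonyl)-3-phenyloxaziridine; H2O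
Reagents that add atoms: 2-(phenylsulfonyl)-3-phenyloxaziridine, O=S(=O)(c1ccccc1)N1OC1c1ccccc1
Why: Base opens the hemiketal to the keto alkoxide and the C6 potassium enolate is hydroxylated by the N-sulfonyloxaziridine (enolate oxidation) on the face anti to the axial C20 carbon; the hemiketal re-closes on work-up and the C6 configuration is immaterial because C6 becomes the aldehyde carbon.

Step 15
Reactants: 21 6-hydroxy-7,20-epoxy hemiketal
Product: 22 3,6-bis(tert-butyldimethylsilyl) ether of 21
Conditions: TBSOTf (2.5 equiv), 2,6-lutidine, CH2Cl2, −40 → 0 °C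
Reagents that add atoms: tert-butyldimethylsilyl triflate, CC(C)(C)[Si](C)(C)OS(=O)(=O)C(F)(F)F
Why: Silyl triflate silylation of the two secondary hydroxyls (C3, C6) at low temperature, the tertiary hemiketal hydroxyl being too hindered to react, so that only C1 is acetylated later.

Step 16
Reactants: 22 3,6-bis(tert-butyldimethylsilyl) ether
Product: 23 1-ketone (3,6-bis-silyl ether; 7,20-hemiketal)
Conditions: oxalic acid (cat.), THF/H2O, 0 °C
Reagents that add atoms: water, O
Why: Mild acid hydrolysis of the methyl enol ether (C-protonation at C2, hydration of the oxocarbenium ion, loss of methanol) unveils the C1 ketone without touching the silyl ethers or the hemiketal.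

Step 17
Reactants: 23 1-ketone
Product: 24 1-alcohol (1-OH cis to C20)
Conditions: NaBH4, MeOH/CH2Cl2, −20 °C
Reagents that add atoms: none
Why: Borohydride reduction with axial hydride delivery on the face opposite to the axial C20 carbon gives the equatorial C1 alcohol cis to C20; the C7 carbonyl is masked as the hemiketal.

Step 18
Reactants: 24 1-alcohol
Product: 25 1-acetate
Conditions: Ac2O, pyridine, DMAP (cat.), CH2Cl2, rt
Reagents that add atoms: acetic anhydride, CC(=O)OC(C)=O
Why: DMAP-catalysed acylation of the only free secondary hydroxyl (C1); the tertiary hemiketal hydroxyl is not acylated.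

Step 19
Reactants: 25 1-acetate
Product: 26 15-exo-alcohol (15-OH anti to the C9–C11–C12 bridge; C15 epimer of the target carbinol)
Conditions: SeO2 (0.3 equiv), t-BuOOH, CH2Cl2, rt
Reagents that add atoms: tert-butyl hydroperoxide, CC(C)(C)OO (terminal oxidant; the oxygen is transferred through catalytic selenium dioxide, O=[Se]=O)
Why: SeO2 allylic oxidation (ene reaction followed by [2,3]-sigmatropic shift) hydroxylates C15, the only non-bridgehead allylic position, from the open exo face of ring D and returns the exocyclic alkene; this gives the C15 epimer of the target carbinol.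

Step 20
Reactants: 26 15-exo-alcohol
Product: 27 16-en-15-one
Conditions: Dess–Martin periodinane, pyridine, CH2Cl2, 0 °C
Reagents that add atoms: none
Why: Dess–Martin oxidation of the allylic alcohol to the enone prepares the stereochemical correction at C15.

Step 21
Reactants: 27 16-en-15-one
Product: 28 15-endo-alcohol (15-OH syn to the C9–C11–C12 bridge, as in the target)
Conditions: NaBH4, CeCl3·7H2O, MeOH, −78 °C
Reagents that add atoms: none
Why: Luche 1,2-reduction of the enone with hydride delivery from the exo face of the bicyclo[3.2.1]octane, anti to the C9–C11–C12 bridge and its axial C11 hydrogen, gives the endo C15 carbinol of the target; the acetate and the hemiketal-masked C7 survive.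

Step 22
Reactants: 28 15-endo-alcohol
Product: 29 1-acetoxy-3,6,7,15-tetrahydroxy-7,20-epoxy-ent-kaur-16-ene
Conditions: HF·pyridine, pyridine/THF, 0 °C → rt
Reagents that add atoms: none
Why: Buffered fluoride cleavage of the two silyl ethers, under which the acetate does not migrate.

Step 23
Reactants: 29 1-acetoxy-3,6,7,15-tetrahydroxy-7,20-epoxy-ent-kaur-16-ene
Product: 30 target (CNP0536233.1)
Conditions: NaIO4, THF/H2O, rt
Reagents that add atoms: none
Why: Periodate glycol cleavage of the C6–C7 bond of the 6-hydroxy-7-hemiketal (Malaprade reaction) turns C6 into the aldehyde and the hemiketal carbon C7 into the lactone carbonyl already bonded to O–C20, giving the 7,20-lactone with no stereocentre touched.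

**Compound list**

1 | methyl propiolate | C#CC(=O)OC | starting material
2 | methyl 3-bromopropiolate | BrC#CC(=O)OC | intermediate
3 | buta-1,3-diene | C=CC=C | starting material
4 | methyl 2-bromocyclohexa-1,4-diene-1-carboxylate | COC(=O)C1=C(Br)CC=CC1 | intermediate
5 | (2-bromocyclohexa-1,4-dien-1-yl)methanol | OCC1=C(Br)CC=CC1 | intermediate
6 | 2-bromocyclohexa-1,4-diene-1-carbaldehyde | O=CC1=C(Br)CC=CC1 | intermediate
7 | (1R)-1-(2-bromocyclohexa-1,4-dien-1-yl)but-3-en-1-ol | C=CC[C@@H](O)C1=C(Br)CC=CC1 | intermediate
8 | (1R)-1-(2-bromocyclohexa-1,4-dien-1-yl)-4-methylpent-3-en-1-ol | CC(C)=CC[C@@H](O)C1=C(Br)CC=CC1 | intermediate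
9 | 4-methoxy-2H-pyran-2-one | COC1=CC(=O)OC=C1 | starting material
10 | 3-bromo-4-methoxy-2H-pyran-2-one | COC1=C(Br)C(=O)OC=C1 | intermediate
11 | pinacol boronate of 8 (Bpin in place of Br; not isolated) | CC(C)=CC[C@@H](O)C1=C(B2OC(C)(C)C(C)(C)O2)CC=CC1 | intermediate
12 | 3-{2-[(1R)-1-hydroxy-4-methylpent-3-en-1-yl]cyclohexa-1,4-dien-1-yl}-4-methoxy-2H-pyran-2-one | CC(C)=CC[C@@H](O)C1=C(CC=CC1)C2=C(OC)C=COC2=O | intermediate
13 | lactone-bridged cycloadduct (rings A, B, C; C1 enol ether; C20(=O)–O–C3 bridge; (7R)-OH) | COC1=C[C@@H]2C(C)(C)[C@H]3C[C@@H](O)C4=C(CC=CC4)[C@]13C(=O)O2 | intermediate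
14 | Δ8(9)-7-ketone | COC1=C[C@@H]2C(C)(C)[C@H]3CC(=O)C4=C(CC=CC4)[C@]13C(=O)O2 | intermediate
15 | lithium C7–C8 enolate with H-9 trans to C20 (not isolated) | [Li+].COC1=C[C@@H]2C(C)(C)[C@H]3CC([O-])=C4CC=CC[C@H]4[C@]13C(=O)O2 | intermediate
16 | C8-(2-bromoallyl) 7-ketone | COC1=C[C@@H]2C(C)(C)[C@H]3CC(=O)[C@@]4(CC(Br)=C)CC=CC[C@H]4[C@]13C(=O)O2 | intermediate
17 | lactone-bridged ent-kaur-16-en-7-one (C1 methyl enol ether) | C=C1[C@@H]2CC[C@@H]3[C@](C2)(C(=O)C[C@@H]4C(C)(C)[C@H]5C=C(OC)[C@@]34C(=O)O5)C1 | intermediate
18 | lithium C6–C7 enolate of 17 (not isolated) | [Li+].C=C1[C@@H]2CC[C@@H]3[C@](C2)(C([O-])=C[C@@H]4C(C)(C)[C@H]5C=C(OC)[C@@]34C(=O)O5)C1 | intermediate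
19 | 7,20-epoxy hemiketal with 3-OH and C1 methyl enol ether | C=C1[C@@H]2CC[C@@H]3[C@](C2)([C@@]4(O)C[C@@H]5C(C)(C)[C@H](O)C=C(OC)[C@@]35CO4)C1 | intermediate
20 | tripotassium salt: C6–C7 enolate with C3 and C20 alkoxides (not isolated) | [K+].[K+].[K+].C=C1[C@@H]2CC[C@@H]3[C@](C2)(C([O-])=C[C@@H]4C(C)(C)[C@H]([O-])C=C(OC)[C@@]34C[O-])C1 | intermediate
21 | 6-hydroxy-7,20-epoxy hemiketal | C=C1[C@@H]2CC[C@@H]3[C@](C2)([C@@]4(O)[C@@H](O)[C@@H]5C(C)(C)[C@H](O)C=C(OC)[C@@]35CO4)C1 | intermediate
22 | 3,6-bis(tert-butyldimethylsilyl) ether of 21 | C=C1[C@@H]2CC[C@@H]3[C@](C2)([C@@]4(O)[C@@H](O[Si](C)(C)C(C)(C)C)[C@@H]5C(C)(C)[C@H](O[Si](C)(C)C(C)(C)C)C=C(OC)[C@@]35CO4)C1 | intermediate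
23 | 1-ketone | C=C1[C@@H]2CC[C@@H]3[C@](C2)([C@@]4(O)[C@@H](O[Si](C)(C)C(C)(C)C)[C@@H]5C(C)(C)[C@H](O[Si](C)(C)C(C)(C)C)CC(=O)[C@@]35CO4)C1 | intermediate
24 | 1-alcohol (1-OH cis to C20) | C=C1[C@@H]2CC[C@@H]3[C@](C2)([C@@]4(O)[C@@H](O[Si](C)(C)C(C)(C)C)[C@@H]5C(C)(C)[C@H](O[Si](C)(C)C(C)(C)C)C[C@H](O)[C@@]35CO4)C1 | intermediate
25 | 1-acetate | C=C1[C@@H]2CC[C@@H]3[C@](C2)([C@@]4(O)[C@@H](O[Si](C)(C)C(C)(C)C)[C@@H]5C(C)(C)[C@H](O[Si](C)(C)C(C)(C)C)C[C@H](OC(C)=O)[C@@]35CO4)C1 | intermediate
26 | 15-exo-alcohol (15-epimer) | C=C1[C@@H]2CC[C@@H]3[C@](C2)([C@@]4(O)[C@@H](O[Si](C)(C)C(C)(C)C)[C@@H]5C(C)(C)[C@H](O[Si](C)(C)C(C)(C)C)C[C@H](OC(C)=O)[C@@]35CO4)[C@H]1O | intermediate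
27 | 16-en-15-one | C=C1[C@@H]2CC[C@@H]3[C@](C2)([C@@]4(O)[C@@H](O[Si](C)(C)C(C)(C)C)[C@@H]5C(C)(C)[C@H](O[Si](C)(C)C(C)(C)C)C[C@H](OC(C)=O)[C@@]35CO4)C1=O | intermediate
28 | 15-endo-alcohol | C=C1[C@@H]2CC[C@@H]3[C@](C2)([C@@]4(O)[C@@H](O[Si](C)(C)C(C)(C)C)[C@@H]5C(C)(C)[C@H](O[Si](C)(C)C(C)(C)C)C[C@H](OC(C)=O)[C@@]35CO4)[C@@H]1O | intermediate
29 | 1-acetoxy-3,6,7,15-tetrahydroxy-7,20-epoxy-ent-kaur-16-ene | C=C1[C@@H]2CC[C@@H]3[C@](C2)([C@@]4(O)[C@@H](O)[C@@H]5C(C)(C)[C@H](O)C[C@H](OC(C)=O)[C@@]35CO4)[C@@H]1O | intermediate
30 | CNP0536233.1 (1-acetoxy-3,15-dihydroxy-6-oxo-6,7-seco-ent-kaur-16-en-7,20-olide) | C=C1[C@@H]2CC[C@@H]3[C@](C2)(C(=O)OC[C@]32[C@@H](OC(C)=O)C[C@@H](O)C(C)(C)[C@H]2C=O)[C@@H]1O | target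

**Step count and risks**

Total: 23 steps. Longest linear sequence: 22 steps (steps 1–6 and 8–23); step 7 is a one-step side branch.

Steps most likely to fail:

1. Step 9. What may go wrong: the hydrogen bond may not organise the transition state, so exo/endo and face discrimination is lost (the endo mode gives the opposite C10/C3 configuration). The congested triene may also react slowly, with aromatisation of ring C competing. Fallback: the hydrogen bond is replaced by a temporary covalent metal tether, a Lewis-acid-templated Diels–Alder reaction. Setting out from 12, Me3Al (1.0 equiv, toluene, −78 → 0 °C) converts the carbinol into the dimethylaluminium alkoxide F1. Its aluminium is bound to the C7 oxygen and chelates the pyranone carbonyl, which fixes the exo geometry and activates the diene. Warming to about 50 °C gives the cycloadduct aluminium alkoxide F2. Work-up with aq. potassium sodium tartrate returns the route at 13.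

2. Step 13. What may go wrong: incomplete or reversible enolisation, so that hydride also attacks C7 and the ketone needed for the hemiketal is over-reduced. Fallback: the ketone is protected as an isolated silyl enol ether instead of in the flask. Setting out from 17, LiN(i-Pr)2 and then TBSCl (THF, −78 °C, through enolate 18) give the tert-butyldimethylsilyl enol ether F4. LiAlH4 (THF, 0 °C) then reduces the lactone to the diol F5. Bu4NF (THF, 0 °C) cleaves the silyl enol ether, and the freed ketone closes onto the C20 hydroxyl, returning the route at 19.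

3. Step 11. What may go wrong: proton transfer in liquid ammonia quenches the enolate before alkylation, amide base eliminates HBr from the electrophile, or excess metal attacks the lactone. Fallback: reduction and alkylation are separated. Setting out from 14, the same Li/t-BuOH/NH3 reduction gives lithium enolate 15, which is trapped with Me3SiCl/Et3N as the trimethylsilyl enol ether F3 and isolated. Fluoride-promoted alkylation (benzyltrimethylammonium fluoride, 2,3-dibromopropene, THF, 4 Å molecular sieves) then delivers the bromoallyl group to the same face, returning the route at 16.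

**Further compounds**

F1 | step 9 | dimethylaluminium alkoxide of 12 | CC(C)=CC[C@@H](O[Al](C)C)C1=C(CC=CC1)C2=C(OC)C=COC2=O
F2 | step 9 | dimethylaluminium alkoxide of cycloadduct 13 | COC1=C[C@@H]2C(C)(C)[C@H]3C[C@@H](O[Al](C)C)C4=C(CC=CC4)[C@]13C(=O)O2
F3 | step 11 | trimethylsilyl enol ether (C7–C8) with H-9 trans to C20 | COC1=C[C@@H]2C(C)(C)[C@H]3CC(O[Si](C)(C)C)=C4CC=CC[C@H]4[C@]13C(=O)O2
F4 | step 13 | tert-butyldimethylsilyl enol ether (C6–C7) of 17 | C=C1[C@@H]2CC[C@@H]3[C@](C2)(C(O[Si](C)(C)C(C)(C)C)=C[C@@H]4C(C)(C)[C@H]5C=C(OC)[C@@]34C(=O)O5)C1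
F5 | step 13 | C3,C20-diol carrying the C6–C7 silyl enol ether | C=C1[C@@H]2CC[C@@H]3[C@](C2)(C(O[Si](C)(C)C(C)(C)C)=C[C@@H]4C(C)(C)[C@H](O)C=C(OC)[C@@]34CO)C1
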